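**Retrosynthetic overview** (locants are those of the hexahydro-1H-indene core of the target)
- Target 24 ← oxidation of the C2 carbinol of hydroxy acid 23.
- 23 ← intramolecular Diels–Alder reaction of tetraene acid 22; the cyclohexene and cyclopentane rings close together (bonds C3a–C7a and C4–C5), trans-fused.
- 22 ← Suzuki union (C6–C7 bond) of alkenylboronate acid 13 with trienyl iodide 21.
- 13 ← cross-metathesis of 11 with 2-ethylacrylic acid; 11 ← paired-electrolysis pentenylation of alcohol 8 (C2–C3 bond), where the C1 methyl centre bought in methyl (R)-3-hydroxy-2-methylpropanoate sets C2 and C3.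
- 21 ← methylalumination/iodination of dienyne 19 ← copper-catalysed styryl addition to ethyl pent-2-ynoate.

Assumption: the C2 carbinol made in step 5 is only a relay stereocentre (oxidised in step 14), so the route is drawn for the Felkin/anti isomer that the chromium addition should favour.

**Step 1**
Reactants: 1 methyl (R)-3-hydroxy-2-methylpropanoate
Product: 2 methyl (R)-3-[(tert-butyldimethylsilyl)oxy]-2-methylpropanoate
Conditions: TBSCl, imidazole, CH2Cl2, 20 °C
Reagents that add atoms: tert-butyldimethylsilyl chloride, CC(C)(C)[Si](C)(C)Cl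
Why: Imidazole-promoted silylation of the primary alcohol (silyl ether protection) leaves the bought stereocentre untouched.

**Step 2**
Reactants: 2 methyl (R)-3-[(tert-butyldimethylsilyl)oxy]-2-methylpropanoate
Product: 4 (S)-tert-butyldimethyl[(2-methylbut-3-yn-1-yl)oxy]silane, via silyloxy aldehyde 3 (not isolated)
Conditions: i-Bu2AlH (1.05 equiv), CH2Cl2, −78 °C; then MeOH, K2CO3, dimethyl (1-diazo-2-oxopropyl)phosphonate, −78 → 20 °C
Reagents that add atoms: dimethyl (1-diazo-2-oxopropyl)phosphonate, COP(=O)(OC)C(=[N+]=[N-])C(C)=O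
Why: Partial ester reduction to the aldehyde is followed in the same flask by Ohira–Bestmann (Seyferth–Gilbert) homologation, whose mild carbonate/methanol conditions keep the α-methyl stereocentre intact.

**Step 3**
Reactants: 4 (S)-tert-butyldimethyl[(2-methylbut-3-yn-1-yl)oxy]silane
Product: 6 (S)-tert-butyldimethyl[(2-methylpent-3-yn-1-yl)oxy]silane, via lithium acetylide 5 (not isolated)
Conditions: n-BuLi, THF, −78 °C; then MeI, −78 → 20 °C
Reagents that add atoms: iodomethane, CI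
Why: Acetylide alkylation, that is, deprotonation of the terminal alkyne and SN2 methylation.

**Step 4**
Reactants: 6 (S)-tert-butyldimethyl[(2-methylpent-3-yn-1-yl)oxy]silane
Product: 8 (2S,3Z)-2-methyl-4-(4,4,5,5-tetramethyl-1,3,2-dioxaborolan-2-yl)pent-3-en-1-ol, via silyl ether 7 (not isolated)
Conditions: pinacolborane (1.5 equiv), Cp2Zr(H)Cl (10 mol%), Et3N (10 mol%), neat, 60 °C; then MeOH, camphorsulfonic acid (10 mol%), 20 °C
Reagents that add atoms: pinacolborane, B1OC(C)(C)C(C)(C)O1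
Why: Zirconocene-hydride-catalysed syn-hydroboration puts boron on the less hindered, methyl-bearing alkyne carbon (chain trans to boron), and acidic methanolysis then removes the primary silyl ether in the same flask.

**Step 5**
Reactants: 8 (2S,3Z)-2-methyl-4-(4,4,5,5-tetramethyl-1,3,2-dioxaborolan-2-yl)pent-3-en-1-ol; 9 (E)-1-chloropent-2-ene
Product: 11 (3S,4R,5S,6Z)-3-ethyl-5-methyl-7-(4,4,5,5-tetramethyl-1,3,2-dioxaborolan-2-yl)octa-1,6-dien-4-ol, via boryl aldehyde 10 (not isolated)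
Conditions: CrCl3·3THF (15 mol%), 2,6-lutidine (1.5 equiv), n-Bu4NBF4, MeCN/THF 4:1, undivided cell, TEMPO-grafted graphite-felt anode, Ni-foam cathode, 4 mA constant current, 2.1 F/mol, 20 °C
Reagents that add atoms: none
Why: Proposed new method: a redox-neutral convergent paired electrolysis in which the aminoxyl anode dehydrogenates primary alcohol 8 to aldehyde 10 while the cathode reduces trivalent to divalent chromium, which turns chloride 9 into the (E)-pent-2-enylchromium reagent; this adds at once through a chair Zimmerman–Traxler transition state (ethyl/hydroxyl anti) on the Felkin–Anh face fixed by the bought methyl centre (hydroxyl/methyl syn), the anodically released protons cleave the chromium alkoxide, and the epimerisable β,γ-unsaturated aldehyde never accumulates; the closest known reactions are the chromium-catalysed electroreductive Nozaki–Hiyama allylation with a sacrificial anode, aminoxyl-mediated anodic alcohol oxidation, and hydrogen-auto-transfer carbonyl allylation from the alcohol oxidation level.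

**Step 6**
Reactants: 11 (3S,4R,5S,6Z)-3-ethyl-5-methyl-7-(4,4,5,5-tetramethyl-1,3,2-dioxaborolan-2-yl)octa-1,6-dien-4-ol; 12 2-ethylacrylic acid
Product: 13 (2E,4S,5R,6S,7Z)-2,4-diethyl-5-hydroxy-6-methyl-8-(4,4,5,5-tetramethyl-1,3,2-dioxaborolan-2-yl)nona-2,7-dienoic acid
Conditions: second-generation Hoveyda–Grubbs catalyst RuCl2(H2IMes)(=CH-C6H4-2-O-i-Pr) (10 mol%), 12 (5 equiv), CH2Cl2, 40 °C
Reagents that add atoms: none
Why: Olefin cross-metathesis of the terminal alkene with the 1,1-disubstituted acrylic acid gives the thermodynamically favoured (E)-trisubstituted acid, and the trisubstituted alkenylboronate is inert to the ruthenium carbene.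

**Step 7**
Reactants: 14 ethyl pent-2-ynoate; 15 (E)-(2-phenylethenyl)boronic acid
Product: 16 ethyl (2E,4E)-3-ethyl-5-phenylpenta-2,4-dienoate
Conditions: CuOAc (5 mol%), MeOH, 25 °C
Reagents that add atoms: none
Why: Copper-catalysed conjugate addition of the alkenylboronic acid to the ynoate is a syn-carbometalation followed by protonation, so the styryl group ends cis to hydrogen and trans to the ester.

**Step 8**
Reactants: 16 ethyl (2E,4E)-3-ethyl-5-phenylpenta-2,4-dienoate
Product: 17 (2E,4E)-3-ethyl-5-phenylpenta-2,4-dien-1-ol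
Conditions: i-Bu2AlH (2.4 equiv), CH2Cl2, −78 °C
Reagents that add atoms: none
Why: Clean 1,2-reduction of the conjugated ester by the aluminium hydride without touching the diene geometry.

**Step 9**
Reactants: 17 (2E,4E)-3-ethyl-5-phenylpenta-2,4-dien-1-ol
Product: 18 (2E,4E)-3-ethyl-5-phenylpenta-2,4-dienal
Conditions: MnO2, CH2Cl2, 20 °C
Reagents that add atoms: none
Why: Chemoselective MnO2 oxidation of the allylic alcohol under neutral conditions that do not isomerise the diene.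

**Step 10**
Reactants: 18 (2E,4E)-3-ethyl-5-phenylpenta-2,4-dienal
Product: 19 [(1E,3E)-3-ethylhexa-1,3-dien-5-yn-1-yl]benzene
Conditions: Me3SiCHN2, n-BuLi, THF, −78 → 0 °C
Reagents that add atoms: (trimethylsilyl)diazomethane, C[Si](C)(C)C=[N+]=[N-]
Why: Colvin rearrangement (addition, Peterson-type elimination, 1,2-hydrogen shift of the alkylidene carbene) homologates the enal to the enyne without the methanol conjugate addition that troubles carbonate/methanol conditions.

**Step 11**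
Reactants: 19 [(1E,3E)-3-ethylhexa-1,3-dien-5-yn-1-yl]benzene
Product: 21 [(1E,3E,5E)-3-ethyl-6-iodo-5-methylhexa-1,3,5-trien-1-yl]benzene, via alkenylalane 20 (not isolated)
Conditions: AlMe3 (2 equiv), Cp2ZrCl2 (25 mol%), CH2Cl2, 0 → 20 °C; then I2, THF, −30 °C
Reagents that add atoms: trimethylaluminium, C[Al](C)C; iodine, II
Why: Negishi zirconium-catalysed syn-methylalumination puts methyl on the internal and aluminium on the terminal alkyne carbon, and iodinolysis with retention gives the (E)-iodide.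

**Step 12**
Reactants: 13 (2E,4S,5R,6S,7Z)-2,4-diethyl-5-hydroxy-6-methyl-8-(4,4,5,5-tetramethyl-1,3,2-dioxaborolan-2-yl)nona-2,7-dienoic acid; 21 [(1E,3E,5E)-3-ethyl-6-iodo-5-methylhexa-1,3,5-trien-1-yl]benzene
Product: 22 (2E,4S,5R,6S,7E,9E,11E,13E)-2,4,12-triethyl-5-hydroxy-6,8,10-trimethyl-14-phenyltetradeca-2,7,9,11,13-pentaenoic acid
Conditions: PdCl2(dppf) (5 mol%), aq. K3PO4 (4 equiv), THF, 25 °C, dark; work-up at pH 4
Reagents that add atoms: none
Why: Suzuki–Miyaura coupling joins the two alkenyl partners with retention of both double-bond geometries and tolerates the free hydroxyl and carboxylate.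

**Step 13**
Reactants: 22 (2E,4S,5R,6S,7E,9E,11E,13E)-2,4,12-triethyl-5-hydroxy-6,8,10-trimethyl-14-phenyltetradeca-2,7,9,11,13-pentaenoic acid
Product: 23 (1S,2R,3S,3aR,4R,5R,7aR)-3,4-diethyl-5-[(1E,3E)-2-ethyl-4-phenylbuta-1,3-dien-1-yl]-2-hydroxy-1,5,7-trimethyl-2,3,3a,4,5,7a-hexahydro-1H-indene-4-carboxylic acid
Conditions: toluene (5 mM), BHT (cat.), 90 °C
Reagents that add atoms: none
Why: Thermal intramolecular Diels–Alder reaction through the carboxyl-endo transition state gives the trans-fused bicycle, because the 1,3-anti C1 methyl and C3 ethyl centres each keep their hydrogen in the plane of the adjacent alkene to avoid allylic 1,3-strain, which selects one face of both diene and dienophile and sets C3a, C4, C5 and C7a.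

**Step 14**
Reactants: 23 (1S,2R,3S,3aR,4R,5R,7aR)-3,4-diethyl-5-[(1E,3E)-2-ethyl-4-phenylbuta-1,3-dien-1-yl]-2-hydroxy-1,5,7-trimethyl-2,3,3a,4,5,7a-hexahydro-1H-indene-4-carboxylic acid
Product: 24 (1S,3S,3aR,4R,5R,7aR)-3,4-diethyl-5-[(1E,3E)-2-ethyl-4-phenylbuta-1,3-dien-1-yl]-1,5,7-trimethyl-2-oxo-2,3,3a,4,5,7a-hexahydro-1H-indene-4-carboxylic acid
Conditions: Dess–Martin periodinane, CH2Cl2, 0 → 20 °C
Reagents that add atoms: none
Why: Dess–Martin oxidation of the secondary carbinol is neutral and spares the acid and diene, and the two α-centres already sit trans to their ring neighbours (the thermodynamic arrangement), so they do not drift.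

**Compound list**
1 | methyl (R)-3-hydroxy-2-methylpropanoate | COC(=O)[C@H](C)CO | starting material
2 | methyl (R)-3-[(tert-butyldimethylsilyl)oxy]-2-methylpropanoate | COC(=O)[C@H](C)CO[Si](C)(C)C(C)(C)C | intermediate
3 | (R)-3-[(tert-butyldimethylsilyl)oxy]-2-methylpropanal | O=C[C@H](C)CO[Si](C)(C)C(C)(C)C | intermediate (not isolated)
4 | (S)-tert-butyldimethyl[(2-methylbut-3-yn-1-yl)oxy]silane | C#C[C@H](C)CO[Si](C)(C)C(C)(C)C | intermediate
5 | lithium acetylide of 4 | [Li]C#C[C@H](C)CO[Si](C)(C)C(C)(C)C | intermediate (not isolated)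
6 | (S)-tert-butyldimethyl[(2-methylpent-3-yn-1-yl)oxy]silane | CC#C[C@H](C)CO[Si](C)(C)C(C)(C)C | intermediate
7 | tert-butyldimethyl{[(2S,3Z)-2-methyl-4-(4,4,5,5-tetramethyl-1,3,2-dioxaborolan-2-yl)pent-3-en-1-yl]oxy}silane | C/C(B1OC(C)(C)C(C)(C)O1)=C\[C@H](C)CO[Si](C)(C)C(C)(C)C | intermediate (not isolated)
8 | (2S,3Z)-2-methyl-4-(4,4,5,5-tetramethyl-1,3,2-dioxaborolan-2-yl)pent-3-en-1-ol | C/C(B1OC(C)(C)C(C)(C)O1)=C\[C@H](C)CO | intermediate
9 | (E)-1-chloropent-2-ene | CC/C=C/CCl | starting material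
10 | (2S,3Z)-2-methyl-4-(4,4,5,5-tetramethyl-1,3,2-dioxaborolan-2-yl)pent-3-enal | C/C(B1OC(C)(C)C(C)(C)O1)=C\[C@H](C)C=O | intermediate (not isolated)
11 | (3S,4R,5S,6Z)-3-ethyl-5-methyl-7-(4,4,5,5-tetramethyl-1,3,2-dioxaborolan-2-yl)octa-1,6-dien-4-ol | C/C(B1OC(C)(C)C(C)(C)O1)=C\[C@H](C)[C@@H](O)[C@@H](CC)C=C | intermediate
12 | 2-ethylacrylic acid | C=C(CC)C(=O)O | starting material
13 | (2E,4S,5R,6S,7Z)-2,4-diethyl-5-hydroxy-6-methyl-8-(4,4,5,5-tetramethyl-1,3,2-dioxaborolan-2-yl)nona-2,7-dienoic acid | C/C(B1OC(C)(C)C(C)(C)O1)=C\[C@H](C)[C@@H](O)[C@@H](CC)/C=C(\CC)C(=O)O | intermediate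
14 | ethyl pent-2-ynoate | CCC#CC(=O)OCC | starting material
15 | (E)-(2-phenylethenyl)boronic acid | OB(O)/C=C/c1ccccc1 | starting material
16 | ethyl (2E,4E)-3-ethyl-5-phenylpenta-2,4-dienoate | CCOC(=O)/C=C(CC)/C=C/c1ccccc1 | intermediate
17 | (2E,4E)-3-ethyl-5-phenylpenta-2,4-dien-1-ol | OC/C=C(CC)/C=C/c1ccccc1 | intermediate
18 | (2E,4E)-3-ethyl-5-phenylpenta-2,4-dienal | O=C/C=C(CC)/C=C/c1ccccc1 | intermediate
19 | [(1E,3E)-3-ethylhexa-1,3-dien-5-yn-1-yl]benzene | C#C/C=C(CC)/C=C/c1ccccc1 | intermediate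
20 | dimethyl[(1E,3E,5E)-4-ethyl-2-methyl-6-phenylhexa-1,3,5-trien-1-yl]alane | C[Al](C)/C=C(C)/C=C(CC)/C=C/c1ccccc1 | intermediate (not isolated)
21 | [(1E,3E,5E)-3-ethyl-6-iodo-5-methylhexa-1,3,5-trien-1-yl]benzene | I/C=C(C)/C=C(CC)/C=C/c1ccccc1 | intermediate
22 | (2E,4S,5R,6S,7E,9E,11E,13E)-2,4,12-triethyl-5-hydroxy-6,8,10-trimethyl-14-phenyltetradeca-2,7,9,11,13-pentaenoic acid | CCC(/C=C/c1ccccc1)=C\C(C)=C\C(C)=C\[C@H](C)[C@@H](O)[C@@H](CC)/C=C(\CC)C(=O)O | intermediate
23 | (1S,2R,3S,3aR,4R,5R,7aR)-3,4-diethyl-5-[(1E,3E)-2-ethyl-4-phenylbuta-1,3-dien-1-yl]-2-hydroxy-1,5,7-trimethyl-2,3,3a,4,5,7a-hexahydro-1H-indene-4-carboxylic acid | CCC(/C=C/c1ccccc1)=C\[C@@]1(C)C=C(C)[C@@H]2[C@H]([C@H](CC)[C@H](O)[C@H]2C)[C@@]1(CC)C(=O)O | intermediate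
24 | (1S,3S,3aR,4R,5R,7aR)-3,4-diethyl-5-[(1E,3E)-2-ethyl-4-phenylbuta-1,3-dien-1-yl]-1,5,7-trimethyl-2-oxo-2,3,3a,4,5,7a-hexahydro-1H-indene-4-carboxylic acid | CCC(/C=C/c1ccccc1)=C\[C@@]1(C)C=C(C)[C@@H]2[C@H]([C@H](CC)C(=O)[C@H]2C)[C@@]1(CC)C(=O)O | target

**Step count**
Total: 14 steps. Longest linear sequence: 9 steps (steps 1–6, then 12–14); the iodide branch (steps 7–11) joins at step 12.

**Three steps most likely to fail**

Step 5 (the proposed paired electrolysis). The main risks are redox cross-talk between the anode mediator and divalent chromium, protonolysis of the pentenylchromium reagent before it meets the aldehyde, and only moderate Felkin selectivity. The fallback uses known chemistry, sets out from 8 and comes back at 11. Alcohol 8 is oxidised with Dess–Martin periodinane to aldehyde 10, which is used crude in a stoichiometric Nozaki–Hiyama reaction with CrCl2 and (E)-1-bromopent-2-ene in THF at 0 °C. This passes through the same chair transition state and gives the same anti/Felkin alcohol 11. It makes no compound outside the list (F0).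

Step 6 (cross-metathesis). The terminal alkene carries an allylic ethyl branch and the partner is 1,1-disubstituted, so conversion may be poor. The fallback avoids metathesis altogether, sets out from 8 and comes back at 13. Oxidation of 8 gives aldehyde 10. Anti-selective aldol addition of the lithium (E)-enolate of 2,6-dimethylphenyl butanoate (LDA, THF, −78 °C) gives 2,6-dimethylphenyl (2R,3R,4S,5Z)-2-ethyl-3-hydroxy-4-methyl-6-(4,4,5,5-tetramethyl-1,3,2-dioxaborolan-2-yl)hept-5-enoate F1. LiBH4 reduction gives (2S,3R,4S,5Z)-2-ethyl-4-methyl-6-(4,4,5,5-tetramethyl-1,3,2-dioxaborolan-2-yl)hept-5-ene-1,3-diol F2. TEMPO/PhI(OAc)2 oxidises only the primary alcohol to (2R,3R,4S,5Z)-2-ethyl-3-hydroxy-4-methyl-6-(4,4,5,5-tetramethyl-1,3,2-dioxaborolan-2-yl)hept-5-enal F3. Wittig reaction with methyl 2-(triphenylphosphoranylidene)butanoate gives methyl (2E,4S,5R,6S,7Z)-2,4-diethyl-5-hydroxy-6-methyl-8-(4,4,5,5-tetramethyl-1,3,2-dioxaborolan-2-yl)nona-2,7-dienoate F4, and LiOH hydrolysis returns acid 13.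

Step 13 (intramolecular Diels–Alder reaction). The trisubstituted acrylic acid is a weak dienophile, and at 90 °C a 1,5-hydrogen shift of the diene or a lower diastereomer ratio could intervene. The fallback switches to a more activated aldehyde dienophile that cyclises near room temperature; it sets out from 22 and comes back at 23. LiAlH4 reduces the acid to (2E,4S,5R,6S,7E,9E,11E,13E)-2,4,12-triethyl-6,8,10-trimethyl-14-phenyltetradeca-2,7,9,11,13-pentaene-1,5-diol F5. MnO2 oxidises only the allylic alcohol to (2E,4S,5R,6S,7E,9E,11E,13E)-2,4,12-triethyl-5-hydroxy-6,8,10-trimethyl-14-phenyltetradeca-2,7,9,11,13-pentaenal F6, which cyclises at 20–40 °C to (1S,2R,3S,3aR,4R,5R,7aR)-3,4-diethyl-5-[(1E,3E)-2-ethyl-4-phenylbuta-1,3-dien-1-yl]-2-hydroxy-1,5,7-trimethyl-2,3,3a,4,5,7a-hexahydro-1H-indene-4-carbaldehyde F7. Pinnick oxidation (NaClO2, NaH2PO4, 2-methyl-2-butene) then gives 23.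

**Further compounds**
F0 | step 5 | none | none
F1 | step 6 | 2,6-dimethylphenyl (2R,3R,4S,5Z)-2-ethyl-3-hydroxy-4-methyl-6-(4,4,5,5-tetramethyl-1,3,2-dioxaborolan-2-yl)hept-5-enoate | C/C(B1OC(C)(C)C(C)(C)O1)=C\[C@H](C)[C@@H](O)[C@@H](CC)C(=O)Oc1c(C)cccc1C
F2 | step 6 | (2S,3R,4S,5Z)-2-ethyl-4-methyl-6-(4,4,5,5-tetramethyl-1,3,2-dioxaborolan-2-yl)hept-5-ene-1,3-diol | C/C(B1OC(C)(C)C(C)(C)O1)=C\[C@H](C)[C@@H](O)[C@@H](CC)CO
F3 | step 6 | (2R,3R,4S,5Z)-2-ethyl-3-hydroxy-4-methyl-6-(4,4,5,5-tetramethyl-1,3,2-dioxaborolan-2-yl)hept-5-enal | C/C(B1OC(C)(C)C(C)(C)O1)=C\[C@H](C)[C@@H](O)[C@@H](CC)C=O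
F4 | step 6 | methyl (2E,4S,5R,6S,7Z)-2,4-diethyl-5-hydroxy-6-methyl-8-(4,4,5,5-tetramethyl-1,3,2-dioxaborolan-2-yl)nona-2,7-dienoate | C/C(B1OC(C)(C)C(C)(C)O1)=C\[C@H](C)[C@@H](O)[C@@H](CC)/C=C(\CC)C(=O)OC
F5 | step 13 | (2E,4S,5R,6S,7E,9E,11E,13E)-2,4,12-triethyl-6,8,10-trimethyl-14-phenyltetradeca-2,7,9,11,13-pentaene-1,5-diol | CCC(/C=C/c1ccccc1)=C\C(C)=C\C(C)=C\[C@H](C)[C@@H](O)[C@@H](CC)/C=C(\CC)CO
F6 | step 13 | (2E,4S,5R,6S,7E,9E,11E,13E)-2,4,12-triethyl-5-hydroxy-6,8,10-trimethyl-14-phenyltetradeca-2,7,9,11,13-pentaenal | CCC(/C=C/c1ccccc1)=C\C(C)=C\C(C)=C\[C@H](C)[C@@H](O)[C@@H](CC)/C=C(\CC)C=O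
F7 | step 13 | (1S,2R,3S,3aR,4R,5R,7aR)-3,4-diethyl-5-[(1E,3E)-2-ethyl-4-phenylbuta-1,3-dien-1-yl]-2-hydroxy-1,5,7-trimethyl-2,3,3a,4,5,7a-hexahydro-1H-indene-4-carbaldehyde | CCC(/C=C/c1ccccc1)=C\[C@@]1(C)C=C(C)[C@@H]2[C@H]([C@H](CC)[C@H](O)[C@H]2C)[C@@]1(CC)C=O
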